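**Retrosynthetic overview**
- Chain numbering: C7 = carbonyl carbon, C8 = O–CH, C9 = CH3. The main cut is C7–C1 of the 3,4,5-trimethoxyphenyl ring. It leads to 3,4,5-trimethoxyphenyllithium 9 and methyl(aryloxy)ketene 11, which is released in the flask from the racemic BHT ester 7.
- Enabling feature: the only stereocentre, C8, bears an H and sits next to C7, so C7=C8 can pass through a ketene and then an enolate. The ether O on C8 and the flanking OMe groups of the 2,6-dimethoxy-4-propenylphenyl ring chelate Li and fix the enolate geometry. An enantioselective protonation then sets C8 from racemic material.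
- Second cut: C8–O(aryl), made by SN2 of phenol 2 on racemic BHT 2-bromopropanoate 6. The (E)-propenyl group comes from isomerisation of the allyl group of 1.
- No ring is formed; both benzene rings are bought.

Key step: step 4

Assumption: the sense of induction of the chiral diol on enolate 12 cannot be derived from a closely related case. TADDOL is used as the enantiomer that gives Re-face protonation of C8; both enantiomers are equally available, and a first experiment settles the choice.

Step 1
Reactants: 1 4-allyl-2,6-dimethoxyphenol
Product: 2 (E)-2,6-dimethoxy-4-(prop-1-en-1-yl)phenol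
Conditions: RuHCl(CO)(PPh3)3 (1 mol %), toluene, 80 °C, Ar
Reagents that add atoms: none
Why: Ruthenium-hydride alkene isomerisation (hydrometalation/β-hydride elimination), well known for eugenol-type allylphenols, moves the C=C into conjugation with the ring under thermodynamic control, which favours the (E)-propenyl isomer; residual Z isomer is removed by chromatography or crystallisation.

Step 2
Reactants: 3 2,6-di-tert-butyl-4-methylphenol (BHT); 4 racemic 2-bromopropanoyl bromide
Product: 6 racemic 2,6-di-tert-butyl-4-methylphenyl 2-bromopropanoate, via lithium phenoxide 5 (not isolated)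
Conditions: n-BuLi (1.05 equiv), THF, 0 °C; then 4, 0 °C → rt
Reagents that add atoms: none
Why: O-Acylation of a pre-formed lithium phenoxide with an acyl bromide is the standard way to esters of this very hindered phenol; the α-carbon is racemic and needs no control because step 4 erases it.

Step 3
Reactants: 2 (E)-2,6-dimethoxy-4-(prop-1-en-1-yl)phenol; 6 racemic 2,6-di-tert-butyl-4-methylphenyl 2-bromopropanoate
Product: 7 racemic 2,6-di-tert-butyl-4-methylphenyl 2-[2,6-dimethoxy-4-[(E)-prop-1-en-1-yl]phenoxy]propanoate
Conditions: K2CO3, DMF, 40 °C, Ar
Reagents that add atoms: none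
Why: Williamson-type SN2 displacement of an α-bromo ester by a phenoxide is accelerated by the adjacent carbonyl group, while the two tert-butyl groups shield the ester carbonyl from acyl transfer to the phenoxide; C8 is formed racemic on purpose.

Step 4
Reactants: 7 racemic 2,6-di-tert-butyl-4-methylphenyl 2-[2,6-dimethoxy-4-[(E)-prop-1-en-1-yl]phenoxy]propanoate; 8 5-bromo-1,2,3-trimethoxybenzene
Product: 13 (S)-2-[2,6-dimethoxy-4-[(E)-prop-1-en-1-yl]phenoxy]-1-(3,4,5-trimethoxyphenyl)propan-1-one (target), via aryllithium 9 (not isolated), via ester enolate 10 (not isolated), via ketene 11 (not isolated), via Z-enolate 12 (not isolated)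
Conditions: (a) 8, t-BuLi (2 equiv), Et2O, −78 °C; (b) 7, n-BuLi (1.0 equiv), THF, −78 °C, then solution (a) (1.2 equiv of 9), −78 → 0 °C; (c) TADDOL (2.5 equiv, recovered), using the enantiomer that gives the (S)-ketone, −78 °C; (d) AcOH, THF, −78 °C, then pH 7 buffer
Reagents that add atoms: none
Why: Proposed new method: n-BuLi turns racemic 7 into ester enolate 10, which erases C8 and on warming expels the hindered aryloxide (E1cB) to give methyl(aryloxy)ketene 11; aryllithium 9, present throughout, adds to the ketene carbon C7 in the plane of the C8 substituents and so forms the C7–C1(aryl) bond directly at the ketone oxidation level, the product being stored as enolate 12, which cannot take up a second aryl group. The closest known reaction types are the in situ generation of ketenes from BHT ester enolates with trapping by organolithium reagents to give ketone enolates of defined geometry, the tandem Grignard addition to a ketene followed by enantioselective protonation, and the protonation of tetrasubstituted aryl ketone lithium enolates (2-methyl-1-tetralone type, LiBr present) by TADDOLs; none of these has been shown on an α-aryloxy ketene or enolate, hence the label. No ring is closed. The geometry of 12 is secured by the substrate: the 2,6-dimethoxyaryl group on the ether O turns towards the linear C=C=O unit and blocks that side, so 9 enters next to the methyl group, and the resulting OLi lies cis to the aryloxy oxygen, held in a five-membered O–Li–O chelate backed by one ortho-methoxy group (Z-enolate only). The stereocentre C8 is set by reagent control: TADDOL docks on the chelated lithium through one oxygen and its second, hydrogen-bond-acidified OH delivers the proton to the Re face of C8, so both enantiomers of 7 converge on (S)-13. The step also needs chemoselectivity, since α-deprotonation at −78 °C should outrun carbolithiation and 9 should not add to the electron-rich β-methylstyrene unit, and it needs protection of the labile new centre, which the weakly basic lithium TADDOLate and lithium BHT-oxide together with the AcOH quench at −78 °C should provide.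

**Compound list**
1 | 4-allyl-2,6-dimethoxyphenol | C=CCc1cc(OC)c(O)c(OC)c1 | starting material
2 | (E)-2,6-dimethoxy-4-(prop-1-en-1-yl)phenol | C/C=C/c1cc(OC)c(O)c(OC)c1 | intermediate
3 | 2,6-di-tert-butyl-4-methylphenol (BHT) | Cc1cc(C(C)(C)C)c(O)c(C(C)(C)C)c1 | starting material
4 | racemic 2-bromopropanoyl bromide | CC(Br)C(=O)Br | starting material
5 | lithium 2,6-di-tert-butyl-4-methylphenoxide (not isolated) | Cc1cc(C(C)(C)C)c([O-])c(C(C)(C)C)c1.[Li+] | intermediate
6 | racemic 2,6-di-tert-butyl-4-methylphenyl 2-bromopropanoate | CC(Br)C(=O)Oc1c(C(C)(C)C)cc(C)cc1C(C)(C)C | intermediate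
7 | racemic 2,6-di-tert-butyl-4-methylphenyl 2-[2,6-dimethoxy-4-[(E)-prop-1-en-1-yl]phenoxy]propanoate | C/C=C/c1cc(OC)c(OC(C)C(=O)Oc2c(C(C)(C)C)cc(C)cc2C(C)(C)C)c(OC)c1 | intermediate
8 | 5-bromo-1,2,3-trimethoxybenzene | COc1cc(Br)cc(OC)c1OC | starting material
9 | 3,4,5-trimethoxyphenyllithium (not isolated) | [Li]c1cc(OC)c(OC)c(OC)c1 | intermediate
10 | lithium enolate of ester 7, enolate geometry irrelevant (not isolated) | C/C=C/c1cc(OC)c(OC(C)=C([O-])Oc2c(C(C)(C)C)cc(C)cc2C(C)(C)C)c(OC)c1.[Li+] | intermediate
11 | 2-[2,6-dimethoxy-4-[(E)-prop-1-en-1-yl]phenoxy]prop-1-en-1-one, the methyl(aryloxy)ketene (not isolated) | C/C=C/c1cc(OC)c(OC(C)=C=O)c(OC)c1 | intermediate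
12 | lithium (Z)-2-[2,6-dimethoxy-4-[(E)-prop-1-en-1-yl]phenoxy]-1-(3,4,5-trimethoxyphenyl)prop-1-en-1-olate (not isolated) | C/C=C/c1cc(OC)c(O/C(C)=C(\[O-])c2cc(OC)c(OC)c(OC)c2)c(OC)c1.[Li+] | intermediate
13 | (S)-2-[2,6-dimethoxy-4-[(E)-prop-1-en-1-yl]phenoxy]-1-(3,4,5-trimethoxyphenyl)propan-1-one | C/C=C/c1cc(OC)c(O[C@@H](C)C(=O)c2cc(OC)c(OC)c(OC)c2)c(OC)c1 | target

**Total step count:** 4
**Longest linear sequence:** 3 steps (1 → 2 → 7 → 13, or equally 3 → 6 → 7 → 13)

**Steps most likely to fail**

1. Step 4 (Proposed new method).
 - What may go wrong: incomplete facial discrimination in the proton transfer, proton exchange between enolate 12 and product 13 before the quench (which erodes the enantiomeric purity), or capture of the ketene by enolates instead of by the aryllithium.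
 - Fallback (known chemistry, with the chiral pool replacing the enantioselective protonation): it sets out from 2.
 - A Mitsunobu reaction of 2 with commercial methyl (R)-lactate (PPh3, DIAD, THF, 0 °C → rt) should give, with clean SN2 inversion, methyl (S)-2-[2,6-dimethoxy-4-[(E)-prop-1-en-1-yl]phenoxy]propanoate F1.
 - Aminolysis with MeNH(OMe)·HCl and i-PrMgCl (THF, −20 °C) should give (S)-2-[2,6-dimethoxy-4-[(E)-prop-1-en-1-yl]phenoxy]-N-methoxy-N-methylpropanamide F2.
 - Addition of aryllithium 9 (from 8) at −78 °C with a cold acidic quench (Weinreb ketone synthesis) forms the same C7–C1 bond without touching C8. The fallback comes back to the route at 13.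

2. Step 3.
 - What may go wrong: sluggish substitution because both partners are hindered, so that loss of HBr from the bromo ester takes over, or air oxidation of the electron-rich phenoxide.
 - Fallback (the ether bond is made on a small carboxylate before the bulky ester group is introduced): it sets out from 2.
 - Treatment of 2 with racemic 2-bromopropanoic acid and NaH (2.2 equiv, THF, 0 °C → reflux, then dilute citric acid) should give racemic 2-[2,6-dimethoxy-4-[(E)-prop-1-en-1-yl]phenoxy]propanoic acid F3.
 - 1-Chloro-N,N,2-trimethylprop-1-en-1-amine (CH2Cl2, 0 °C, acid-free conditions that spare the propenyl arene) should give racemic 2-[2,6-dimethoxy-4-[(E)-prop-1-en-1-yl]phenoxy]propanoyl chloride F4.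
 - F4 is added to lithium phenoxide 5 in THF. The fallback comes back to the route at 7.

3. Step 1.
 - What may go wrong: incomplete E/Z selectivity of the double-bond migration, a difficult separation of the isomers, or inhibition of the catalyst by the free phenol.
 - Fallback (the alkene geometry is bought and transferred by cross-coupling instead of being made by isomerisation): it sets out from 6.
 - Alkylation of commercial 4-bromo-2,6-dimethoxyphenol with 6 (K2CO3, DMF, 40 °C) should give racemic 2,6-di-tert-butyl-4-methylphenyl 2-(4-bromo-2,6-dimethoxyphenoxy)propanoate F5.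
 - A stereoretentive Suzuki–Miyaura coupling with commercial (E)-prop-1-en-1-ylboronic acid pinacol ester (Pd(OAc)2/SPhos, K3PO4, dioxane/H2O, 80 °C) follows; the BHT ester should resist the aqueous base. The fallback comes back to the route at 7, so that 1 and 2 are not needed.

**Further compounds**
F1 | step 4 | methyl (S)-2-[2,6-dimethoxy-4-[(E)-prop-1-en-1-yl]phenoxy]propanoate | C/C=C/c1cc(OC)c(O[C@@H](C)C(=O)OC)c(OC)c1
F2 | step 4 | (S)-2-[2,6-dimethoxy-4-[(E)-prop-1-en-1-yl]phenoxy]-N-methoxy-N-methylpropanamide | C/C=C/c1cc(OC)c(O[C@@H](C)C(=O)N(C)OC)c(OC)c1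
F3 | step 3 | racemic 2-[2,6-dimethoxy-4-[(E)-prop-1-en-1-yl]phenoxy]propanoic acid | C/C=C/c1cc(OC)c(OC(C)C(=O)O)c(OC)c1
F4 | step 3 | racemic 2-[2,6-dimethoxy-4-[(E)-prop-1-en-1-yl]phenoxy]propanoyl chloride | C/C=C/c1cc(OC)c(OC(C)C(=O)Cl)c(OC)c1
F5 | step 1 | racemic 2,6-di-tert-butyl-4-methylphenyl 2-(4-bromo-2,6-dimethoxyphenoxy)propanoate | CC(Oc1c(OC)cc(Br)cc1OC)C(=O)Oc1c(C(C)(C)C)cc(C)cc1C(C)(C)C
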